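The target is cut at the aryl–CH bond of the central methine into two 8-acyl-5,7-dihydroxy-2,2-dimethylchromans, joined last by a catalyst-controlled Friedel–Crafts addition to an ortho-quinone methide. Both chromans come from one ester-blocked intermediate whose O-ring is first made one atom too small: HBr ionises a 2-(2-hydroxypropan-2-yl)-2,3-dihydrobenzofuran, ring oxygen O1 bridges to the carbinol carbon (oxiranium ion), and bromide opening inserts the C(CH3)2 carbon between O1 and the ring, giving the dihydropyran ring O1–C2–C3–C4–C4a–C8a of the isobutyryl-bearing chroman (ring B). The step exploits the tertiary ether unit O1–C2(CH3)2 of that ring: the gem-dimethyl carbon carries the cation and O1 acts as neighbouring group.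

Key step: step 3

Assumption: (2R)-2-methylbutanoic acid is taken as a commercial, enantiopure starting material; chroman atoms are numbered O1, C2, C3, C4, C4a, C5 to C8, C8a throughout.

Step 1
Reactants: 1 methyl 2,4,6-trihydroxybenzoate; 2 1-bromo-3-methylbut-2-ene (prenyl bromide)
Product: 3 methyl 2,4,6-trihydroxy-3-(3-methylbut-2-en-1-yl)benzoate
Conditions: NaOMe (1 equiv), MeOH, 0 °C to rt, 1 in twofold excess
Reagents that add atoms: none
Why: C-prenylation of the ambident phloroglucinol anion in a protic medium (Friedel–Crafts-type SN2 alkylation at carbon), in which the two free ring carbons are equivalent by symmetry, so only over-alkylation has to be held back by the excess of 1.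

Step 2
Reactants: 3 methyl 2,4,6-trihydroxy-3-(3-methylbut-2-en-1-yl)benzoate
Product: 5 methyl 4,6-dihydroxy-2-(2-hydroxypropan-2-yl)-2,3-dihydro-1-benzofuran-5-carboxylate (racemic), via epoxide 4 (not isolated)
Conditions: mCPBA, CH2Cl2, 0 °C; aq. NaHCO3 wash; then K2CO3 (0.2 equiv), MeOH, rt
Reagents that add atoms: mCPBA (3-chloroperbenzoic acid), O=C(OO)c1cccc(Cl)c1
Why: Prilezhaev epoxidation of the trisubstituted alkene, then base-mediated 5-exo-tet opening of the epoxide at its secondary carbon by the phenoxide of the para hydroxyl (the most acidic one, the ortho hydroxyls being tied to the ester by hydrogen bonds), should give the dihydrobenzofuran as a racemate whose single stereocenter is erased in step 4.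

Step 3
Reactants: 5 methyl 4,6-dihydroxy-2-(2-hydroxypropan-2-yl)-2,3-dihydro-1-benzofuran-5-carboxylate
Product: 7 methyl 3-bromo-5,7-dihydroxy-2,2-dimethyl-3,4-dihydro-2H-chromene-6-carboxylate (racemic), via tertiary bromide 6 (not isolated)
Conditions: HBr (33% in AcOH, 3 equiv), CH2Cl2 (dilute), 0 °C to rt
Reagents that add atoms: hydrogen bromide, Br
Why: Acid ionises the tertiary carbinol with help from ring oxygen O1, which closes a bridged aryl oxiranium ion (3-exo-tet), and bromide opens this ion at the secondary ring carbon with cleavage of the old O1–CH bond, so the C(CH3)2 carbon is inserted between O1 and the ring and the five-membered dihydrofuran ring grows to the six-membered dihydropyran ring (opening in the endo sense, net 1,2-oxygen shift of Wagner–Meerwein type). The closest known reaction type is the oxiranium-mediated enlargement of 2-(1-hydroxyalkyl)tetrahydrofurans to 3-substituted tetrahydropyrans and of 2-(hydroxyisopropyl)dihydrobenzofurans to 3-substituted 2,2-dimethylchromans. Bromide attack at the carbinol carbon gives tertiary bromide 6, which should re-ionise with the same anchimeric assistance, so the mixture is expected to drain under thermodynamic control to the less strained secondary bromide 7. The new C3 stereocenter forms with inversion at the former C2 of racemic 5, is therefore racemic, and is erased in step 4. The selectivity needed is bromide capture over proton loss (isopropenyl or 2-isopropylbenzofuran formation) and over attack of the cation on the free ring carbon of a second molecule, which the high bromide concentration, the low temperature and dilution should secure.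

Step 4
Reactants: 7 methyl 3-bromo-5,7-dihydroxy-2,2-dimethyl-3,4-dihydro-2H-chromene-6-carboxylate
Product: 8 methyl 5,7-dihydroxy-2,2-dimethyl-3,4-dihydro-2H-chromene-6-carboxylate
Conditions: Bu3SnH (1.5 equiv, 0.5 M), AIBN (cat.), benzene, 80 °C
Reagents that add atoms: none
Why: Radical chain dehalogenation with tin hydride, in which the high stannane concentration should make hydrogen transfer to the secondary C3 radical faster than beta-scission of the adjacent C2–O1 bond, removes the halogen and the only stereocenter.

Step 5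
Reactants: 8 methyl 5,7-dihydroxy-2,2-dimethyl-3,4-dihydro-2H-chromene-6-carboxylate; 9 2-methylpropanoyl chloride (isobutyryl chloride)
Product: 10 methyl 5,7-dihydroxy-2,2-dimethyl-8-(2-methylpropanoyl)-3,4-dihydro-2H-chromene-6-carboxylate
Conditions: AlCl3 (3 equiv), CH2Cl2/MeNO2, 0 °C to rt; aq. HCl work-up
Reagents that add atoms: none
Why: Friedel–Crafts acylation at C8, the only unsubstituted ring carbon and one activated by three oxygen donors, so the ester at C6 serves as a blocking group that places the acyl group next to O1 without regiochemical choice.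

Step 6
Reactants: 10 methyl 5,7-dihydroxy-2,2-dimethyl-8-(2-methylpropanoyl)-3,4-dihydro-2H-chromene-6-carboxylate
Product: 12 1-(5,7-dihydroxy-2,2-dimethyl-3,4-dihydro-2H-chromen-8-yl)-2-methylpropan-1-one (fragment B), via carboxylic acid 11 (not isolated)
Conditions: LiI (5 equiv), EtOAc, reflux; then 1 M HCl, THF, 50 °C
Reagents that add atoms: none
Why: SN2 demethylation of the hindered, chelated ester by iodide followed by acid-promoted ipso-protodecarboxylation, which 2,4,6-trioxygenated benzoic acids undergo on gentle warming, removes the blocking group and frees C6–H for the coupling.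

Step 7
Reactants: 13 (2R)-2-methylbutanoic acid
Product: 14 (2R)-2-methylbutanoyl chloride
Conditions: (COCl)2, DMF (cat.), CH2Cl2, 0 °C to rt; used crude
Reagents that add atoms: oxalyl chloride, O=C(Cl)C(=O)Cl
Why: Acid chloride formation through the Vilsmeier-type chloroiminium species runs without base below room temperature, so no ketene can form and the alpha stereocenter should stay (R).

Step 8
Reactants: 8 methyl 5,7-dihydroxy-2,2-dimethyl-3,4-dihydro-2H-chromene-6-carboxylate; 14 (2R)-2-methylbutanoyl chloride
Product: 15 methyl 5,7-dihydroxy-2,2-dimethyl-8-[(2R)-2-methylbutanoyl]-3,4-dihydro-2H-chromene-6-carboxylate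
Conditions: AlCl3 (3 equiv), CH2Cl2/MeNO2, −10 °C to rt; aq. HCl work-up
Reagents that add atoms: none
Why: Friedel–Crafts acylation at the only free ring carbon as in step 5, run cold and without amine base so that the acylium ion is not deprotonated and the (R) stereocenter of 14 should pass unchanged into 15.

Step 9
Reactants: 15 methyl 5,7-dihydroxy-2,2-dimethyl-8-[(2R)-2-methylbutanoyl]-3,4-dihydro-2H-chromene-6-carboxylate
Product: 17 (2R)-1-(5,7-dihydroxy-2,2-dimethyl-3,4-dihydro-2H-chromen-8-yl)-2-methylbutan-1-one (fragment A), via carboxylic acid 16 (not isolated)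
Conditions: LiI (5 equiv), EtOAc, reflux; then 1 M HCl, THF, 50 °C
Reagents that add atoms: none
Why: The same iodide-mediated ester cleavage and protodecarboxylation as in step 6, chosen because it avoids strong base and hot strong acid and should therefore not enolise the ketone next to the (R) stereocenter.

Step 10
Reactants: 18 6-methylheptan-1-ol
Product: 19 6-methylheptanal
Conditions: TEMPO (10 mol %), PhI(OAc)2 (1.1 equiv), CH2Cl2, rt
Reagents that add atoms: none
Why: Oxoammonium (TEMPO-catalysed) oxidation of the primary alcohol with PhI(OAc)2 as terminal oxidant should stop at the aldehyde without over-oxidation.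

Step 11
Reactants: 12 1-(5,7-dihydroxy-2,2-dimethyl-3,4-dihydro-2H-chromen-8-yl)-2-methylpropan-1-one; 19 6-methylheptanal
Product: 20 1-{5,7-dihydroxy-2,2-dimethyl-6-[6-methyl-1-(4-methylbenzenesulfonyl)heptyl]-3,4-dihydro-2H-chromen-8-yl}-2-methylpropan-1-one (racemic)
Conditions: p-TolSO2Na (3 equiv), 19 (3 equiv), HCO2H/H2O, rt
Reagents that add atoms: sodium 4-methylbenzenesulfinate, Cc1ccc(S(=O)[O-])cc1.[Na+]
Why: Three-component Mannich-type condensation in which C6 of 12, the only free ring carbon, adds to the aldehyde, the carbinol loses water to an ortho-quinone methide and the excess sulfinate traps it (sulfa-Michael addition) before a second molecule of 12 can, giving a storable precursor whose racemic stereocenter is erased in step 12.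

Step 12
Reactants: 20 1-{5,7-dihydroxy-2,2-dimethyl-6-[6-methyl-1-(4-methylbenzenesulfonyl)heptyl]-3,4-dihydro-2H-chromen-8-yl}-2-methylpropan-1-one; 17 (2R)-1-(5,7-dihydroxy-2,2-dimethyl-3,4-dihydro-2H-chromen-8-yl)-2-methylbutan-1-one
Product: 22 (2R)-1-{6-[(1R)-1-(5,7-dihydroxy-2,2-dimethyl-8-(2-methylpropanoyl)-3,4-dihydro-2H-chromen-6-yl)-6-methylheptyl]-5,7-dihydroxy-2,2-dimethyl-3,4-dihydro-2H-chromen-8-yl}-2-methylbutan-1-one (target), via ortho-quinone methide 21 (not isolated)
Conditions: N-[3,5-bis(trifluoromethyl)phenyl]squaramide derived from 9-amino-9-deoxy-epi-quinidine or 9-amino-9-deoxy-epi-quinine (10 mol %, whichever pseudo-enantiomer leads to the (R) methine), Na2CO3 (1.2 equiv), CH2Cl2/H2O, 0 °C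
Reagents that add atoms: none
Why: Base-induced 1,4-elimination of sulfinate releases ortho-quinone methide 21, and in the Friedel–Crafts-type conjugate addition the bifunctional catalyst (squaramide N–H bonds to the quinone methide carbonyl, protonated quinuclidine paired with the phenoxide of 17) should guide C6 of 17 to one face of the methide carbon, so the (R) methine is set under catalyst control, both pseudo-enantiomers being at hand, while the (R) acyl stereocenter is not touched.

Compound list
1 | methyl 2,4,6-trihydroxybenzoate | COC(=O)c1c(O)cc(O)cc1O | starting material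
2 | 1-bromo-3-methylbut-2-ene (prenyl bromide) | CC(C)=CCBr | starting material
3 | methyl 2,4,6-trihydroxy-3-(3-methylbut-2-en-1-yl)benzoate | COC(=O)c1c(O)cc(O)c(CC=C(C)C)c1O | intermediate
4 | methyl 3-[(3,3-dimethyloxiran-2-yl)methyl]-2,4,6-trihydroxybenzoate (racemic) | COC(=O)c1c(O)cc(O)c(CC2OC2(C)C)c1O | intermediate (not isolated)
5 | methyl 4,6-dihydroxy-2-(2-hydroxypropan-2-yl)-2,3-dihydro-1-benzofuran-5-carboxylate (racemic) | COC(=O)c1c(O)cc2OC(C(C)(C)O)Cc2c1O | intermediate
6 | methyl 2-(2-bromopropan-2-yl)-4,6-dihydroxy-2,3-dihydro-1-benzofuran-5-carboxylate (racemic) | COC(=O)c1c(O)cc2OC(C(C)(C)Br)Cc2c1O | intermediate (not isolated)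
7 | methyl 3-bromo-5,7-dihydroxy-2,2-dimethyl-3,4-dihydro-2H-chromene-6-carboxylate (racemic) | COC(=O)c1c(O)cc2OC(C)(C)C(Br)Cc2c1O | intermediate
8 | methyl 5,7-dihydroxy-2,2-dimethyl-3,4-dihydro-2H-chromene-6-carboxylate | COC(=O)c1c(O)cc2OC(C)(C)CCc2c1O | intermediate
9 | 2-methylpropanoyl chloride | CC(C)C(Cl)=O | starting material
10 | methyl 5,7-dihydroxy-2,2-dimethyl-8-(2-methylpropanoyl)-3,4-dihydro-2H-chromene-6-carboxylate | COC(=O)c1c(O)c(C(=O)C(C)C)c2OC(C)(C)CCc2c1O | intermediate
11 | 5,7-dihydroxy-2,2-dimethyl-8-(2-methylpropanoyl)-3,4-dihydro-2H-chromene-6-carboxylic acid | OC(=O)c1c(O)c(C(=O)C(C)C)c2OC(C)(C)CCc2c1O | intermediate (not isolated)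
12 | 1-(5,7-dihydroxy-2,2-dimethyl-3,4-dihydro-2H-chromen-8-yl)-2-methylpropan-1-one (fragment B) | CC(C)C(=O)c1c(O)cc(O)c2c1OC(C)(C)CC2 | intermediate
13 | (2R)-2-methylbutanoic acid | CC[C@@H](C)C(=O)O | starting material
14 | (2R)-2-methylbutanoyl chloride | CC[C@@H](C)C(Cl)=O | intermediate
15 | methyl 5,7-dihydroxy-2,2-dimethyl-8-[(2R)-2-methylbutanoyl]-3,4-dihydro-2H-chromene-6-carboxylate | CC[C@@H](C)C(=O)c1c(O)c(C(=O)OC)c(O)c2c1OC(C)(C)CC2 | intermediate
16 | 5,7-dihydroxy-2,2-dimethyl-8-[(2R)-2-methylbutanoyl]-3,4-dihydro-2H-chromene-6-carboxylic acid | CC[C@@H](C)C(=O)c1c(O)c(C(=O)O)c(O)c2c1OC(C)(C)CC2 | intermediate (not isolated)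
17 | (2R)-1-(5,7-dihydroxy-2,2-dimethyl-3,4-dihydro-2H-chromen-8-yl)-2-methylbutan-1-one (fragment A) | CC[C@@H](C)C(=O)c1c(O)cc(O)c2c1OC(C)(C)CC2 | intermediate
18 | 6-methylheptan-1-ol | CC(C)CCCCCO | starting material
19 | 6-methylheptanal | CC(C)CCCCC=O | intermediate
20 | 1-{5,7-dihydroxy-2,2-dimethyl-6-[6-methyl-1-(4-methylbenzenesulfonyl)heptyl]-3,4-dihydro-2H-chromen-8-yl}-2-methylpropan-1-one (racemic) | CC(C)CCCCC(c1c(O)c2c(c(C(=O)C(C)C)c1O)OC(C)(C)CC2)S(=O)(=O)c1ccc(C)cc1 | intermediate
21 | 7-hydroxy-2,2-dimethyl-6-(6-methylheptylidene)-8-(2-methylpropanoyl)-3,4-dihydro-2H-chromen-5(6H)-one (ortho-quinone methide, alkene geometry not fixed) | CC(C)CCCCC=C1C(=O)C2=C(OC(C)(C)CC2)C(C(=O)C(C)C)=C1O | intermediate (not isolated)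
22 | (2R)-1-{6-[(1R)-1-(5,7-dihydroxy-2,2-dimethyl-8-(2-methylpropanoyl)-3,4-dihydro-2H-chromen-6-yl)-6-methylheptyl]-5,7-dihydroxy-2,2-dimethyl-3,4-dihydro-2H-chromen-8-yl}-2-methylbutan-1-one | CC[C@@H](C)C(=O)c1c(O)c([C@H](CCCCC(C)C)c2c(O)c3c(c(C(=O)C(C)C)c2O)OC(C)(C)CC3)c(O)c2c1OC(C)(C)CC2 | target

Total step count: 12. Longest linear sequence: 8 steps (steps 1, 2, 3, 4, 5, 6, 11 and 12).

Steps most likely to fail:

Step 3. The cation may lose a proton instead of being captured, which leads to the alkene and on to the aromatic 2-isopropylbenzofuran, or the equilibrium may stall at the five-membered bromide. The fallback keeps the ring enlargement but traps with oxygen and removes the C3 substituent by elimination. It sets out from 5: dilute H2SO4 in aqueous dioxane at 50 °C lets water open the same oxiranium ion and should give methyl 3,5,7-trihydroxy-2,2-dimethyl-3,4-dihydro-2H-chromene-6-carboxylate F1. Acid-catalysed dehydration (p-TsOH, toluene, reflux) then gives methyl 5,7-dihydroxy-2,2-dimethyl-2H-chromene-6-carboxylate F2, and hydrogenation (H2, Pd/C, EtOAc) comes back to the route at 8, so step 4 is no longer needed.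

Step 11. The ortho-quinone methide may be captured by a second molecule of 12 to form the symmetric dimer irreversibly, and under acid the sulfone can re-ionise and drift the same way. The fallback sets out from 12: condensation with 19 and 4-methylbenzenethiol under amine catalysis (piperidine, EtOH, rt), where the thiol is the much better trap and no acid is present, should give 1-{5,7-dihydroxy-2,2-dimethyl-6-[6-methyl-1-(4-methylphenylsulfanyl)heptyl]-3,4-dihydro-2H-chromen-8-yl}-2-methylpropan-1-one F3. Oxidation at sulfur (H2O2, Na2WO4 cat., MeOH) comes back to the route at 20.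

Step 12. Facial selectivity at the methide carbon may be poor, for instance through an uncatalysed addition of the free phenoxide of 17 or through reversible ionisation of the product. The fallback sets out from 20 and 17 and replaces catalyst control by separation: coupling with Na2CO3 alone (CH2Cl2/H2O, rt) should give 22 together with its methine epimer (2R)-1-{6-[(1S)-1-(5,7-dihydroxy-2,2-dimethyl-8-(2-methylpropanoyl)-3,4-dihydro-2H-chromen-6-yl)-6-methylheptyl]-5,7-dihydroxy-2,2-dimethyl-3,4-dihydro-2H-chromen-8-yl}-2-methylbutan-1-one F4. The two diastereomers are separated by preparative HPLC on a chiral stationary phase, which comes back to the route at 22.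

Further compounds
F1 | step 3 | methyl 3,5,7-trihydroxy-2,2-dimethyl-3,4-dihydro-2H-chromene-6-carboxylate (racemic) | COC(=O)c1c(O)cc2OC(C)(C)C(O)Cc2c1O
F2 | step 3 | methyl 5,7-dihydroxy-2,2-dimethyl-2H-chromene-6-carboxylate | COC(=O)c1c(O)cc2OC(C)(C)C=Cc2c1O
F3 | step 11 | 1-{5,7-dihydroxy-2,2-dimethyl-6-[6-methyl-1-(4-methylphenylsulfanyl)heptyl]-3,4-dihydro-2H-chromen-8-yl}-2-methylpropan-1-one (racemic) | CC(C)CCCCC(Sc1ccc(C)cc1)c1c(O)c2c(c(C(=O)C(C)C)c1O)OC(C)(C)CC2
F4 | step 12 | (2R)-1-{6-[(1S)-1-(5,7-dihydroxy-2,2-dimethyl-8-(2-methylpropanoyl)-3,4-dihydro-2H-chromen-6-yl)-6-methylheptyl]-5,7-dihydroxy-2,2-dimethyl-3,4-dihydro-2H-chromen-8-yl}-2-methylbutan-1-one | CC[C@@H](C)C(=O)c1c(O)c([C@@H](CCCCC(C)C)c2c(O)c3c(c(C(=O)C(C)C)c2O)OC(C)(C)CC3)c(O)c2c1OC(C)(C)CC2
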